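Cadinane numbering: C1/C6 are the ring-fusion carbons, C7 carries the acrylic acid, C8 the acyloxy group, C10 the exocyclic methylene. Ring B (C1, C6, C7, C8, C9, C10) is a cyclohexane oxygenated at C8 and, latently, at C10, so it is cut into a two-carbon unit (C6=C7) and a 1-alkoxy-3-silyloxy diene (C1=C10–C9=C8). One intramolecular Diels–Alder reaction of an acyclic tetraene, triggered by oxidation to a Z-keto ester, forms C1–C6 and C7–C8, closes rings A and B and sets C1, C6, C7 and C8. A silyloxy stereocentre at C5 steers the face and is later transposed to C15; C1 is then epimerized through the C10 ketone.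

Key step: step 10

Remark: the (S,S)-ProPhenol ligand is assumed to deliver the (R)-carbinol 6; should the sense of induction be the opposite, its (R,R) antipode is used.

Step 1
Reactants: 1 ε-caprolactone
Product: 2 6-hydroxy-N-methoxy-N-methylhexanamide
Conditions: MeNH(OMe)·HCl, AlMe3, CH2Cl2, 0 °C to rt; aq. HCl work-up
Reagents that add atoms: N,O-dimethylhydroxylamine hydrochloride (CNOC.Cl)
Why: Aluminium amide aminolysis of the lactone (Weinreb amide formation) opens the ring to a chain whose carbonyl carbon becomes C10 and whose CH2OH carbon becomes C5.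

Step 2
Reactants: 2 6-hydroxy-N-methoxy-N-methylhexanamide
Product: 3 N-methoxy-N-methyl-6-oxohexanamide
Conditions: Dess–Martin periodinane, NaHCO3, CH2Cl2, 0 °C to rt
Reagents that add atoms: none
Why: Dess–Martin oxidation stops cleanly at the aldehyde and leaves the amide untouched.

Step 3
Reactants: 3 N-methoxy-N-methyl-6-oxohexanamide
Product: 4 5-formyl-N-methoxy-N-methylhex-5-enamide
Conditions: aq. CH2O (37%), pyrrolidine (10 mol%), propionic acid (10 mol%), i-PrOH, 45 °C
Reagents that add atoms: formaldehyde (C=O)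
Why: Amine-catalysed Mannich condensation and elimination (α-methylenation of an aldehyde) puts the future C15 on C4 as an exocyclic methylene, the amide being too weakly acidic to compete.

Step 4
Reactants: 4 5-formyl-N-methoxy-N-methylhex-5-enamide; 5 trimethylsilylacetylene
Product: 6 (6R)-6-hydroxy-N-methoxy-N-methyl-5-methylidene-8-(trimethylsilyl)oct-7-ynamide
Conditions: (S,S)-ProPhenol (20 mol%), Me2Zn (3 equiv), Ph3P=O (20 mol%), toluene, 0 to 4 °C; aq. NH4Cl
Reagents that add atoms: none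
Why: Dinuclear zinc–ProPhenol-catalysed enantioselective alkynylation of the enal, in which the chiral zinc alkoxide pocket selects the aldehyde face, should set the C5 carbinol as R, while the Weinreb amide is inert to the alkynylzinc.

Step 5
Reactants: 6 (6R)-6-hydroxy-N-methoxy-N-methyl-5-methylidene-8-(trimethylsilyl)oct-7-ynamide
Product: 7 (8R)-8-hydroxy-7-methylidene-10-(trimethylsilyl)deca-1,9-diyn-3-one
Conditions: HC≡CMgBr (3.5 equiv), THF, 0 °C; aq. NH4Cl
Reagents that add atoms: ethynylmagnesium bromide (C#C[Mg]Br)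
Why: Weinreb ketone synthesis: the chelated tetrahedral adduct survives until work-up so that a single ethynyl group is added, the free hydroxyl being carried as its magnesium alkoxide.

Step 6
Reactants: 7 (8R)-8-hydroxy-7-methylidene-10-(trimethylsilyl)deca-1,9-diyn-3-one
Product: 9 (1E,8R)-8-hydroxy-1-[(4-methoxyphenyl)methoxy]-7-methylidenedec-1-en-9-yn-3-one, via silyl alkyne 8 (not isolated)
Conditions: 4-methoxybenzyl alcohol (3 equiv), DABCO (10 mol%), CH2Cl2, 0 °C to rt; then TBAF, AcOH, THF, 0 °C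
Reagents that add atoms: 4-methoxybenzyl alcohol (COc1ccc(CO)cc1)
Why: Amine-catalysed oxa-Michael addition to the terminal ynone should give the thermodynamic E β-alkoxy enone (the excess primary alcohol outcompetes the hindered C5 hydroxyl), and buffered fluoride then removes the alkynyl silyl group (protodesilylation).

Step 7
Reactants: 9 (1E,8R)-8-hydroxy-1-[(4-methoxyphenyl)methoxy]-7-methylidenedec-1-en-9-yn-3-one
Product: 10 (1E,3Z,8R)-3,8-bis{[tert-butyl(dimethyl)silyl]oxy}-1-[(4-methoxyphenyl)methoxy]-7-methylidenedeca-1,3-dien-9-yne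
Conditions: TBSOTf (2.5 equiv), Et3N (4 equiv), Et2O, −78 to 0 °C
Reagents that add atoms: tert-butyldimethylsilyl trifluoromethanesulfonate (CC(C)(C)[Si](C)(C)OS(=O)(=O)C(F)(F)F)
Why: Silyl triflate and amine silylate the C5 hydroxyl and, by soft enolisation at the only enolisable position (C1), give the 1-alkoxy-3-silyloxy diene as the Z enol ether, the usual outcome of silyl triflate/amine enolisation of acyclic ketones.

Step 8
Reactants: 10 (1E,3Z,8R)-3,8-bis{[tert-butyl(dimethyl)silyl]oxy}-1-[(4-methoxyphenyl)methoxy]-7-methylidenedeca-1,3-dien-9-yne; 11 tert-butyl glyoxylate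
Product: 13 tert-butyl (5R,9Z,11E)-5,10-bis{[tert-butyl(dimethyl)silyl]oxy}-2-hydroxy-12-[(4-methoxyphenyl)methoxy]-6-methylidenedodeca-9,11-dien-3-ynoate (both C2 epimers), via lithium acetylide 12 (not isolated)
Conditions: n-BuLi (1.0 equiv), THF, −78 °C; then 11, −78 °C; aq. NH4Cl
Reagents that add atoms: none
Why: 1,2-Addition of the lithium acetylide to the glyoxylate aldehyde at low temperature, where the silyl enol ether and the ester are not attacked, adds C11 and C12; the new carbinol centre is left uncontrolled because it is oxidised in step 10.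

Step 9
Reactants: 13 tert-butyl (5R,9Z,11E)-5,10-bis{[tert-butyl(dimethyl)silyl]oxy}-2-hydroxy-12-[(4-methoxyphenyl)methoxy]-6-methylidenedodeca-9,11-dien-3-ynoate
Product: 14 tert-butyl (3Z,5S,9Z,11E)-5,10-bis{[tert-butyl(dimethyl)silyl]oxy}-2-hydroxy-12-[(4-methoxyphenyl)methoxy]-6-methylidenedodeca-3,9,11-trienoate (both C2 epimers)
Conditions: H2 (1 atm), Pd/CaCO3 poisoned with Pb(OAc)2 (Lindlar catalyst), quinoline, EtOAc, rt
Reagents that add atoms: none
Why: Lindlar semi-hydrogenation adds hydrogen syn to the alkyne and should give the Z C6=C7 alkene (the C5 descriptor changes from R to S through CIP priorities only).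

Step 10
Reactants: 14 tert-butyl (3Z,5S,9Z,11E)-5,10-bis{[tert-butyl(dimethyl)silyl]oxy}-2-hydroxy-12-[(4-methoxyphenyl)methoxy]-6-methylidenedodeca-3,9,11-trienoate
Product: 16 tert-butyl 2-[(1S,2R,4aR,8S,8aS)-4,8-bis{[tert-butyl(dimethyl)silyl]oxy}-2-[(4-methoxyphenyl)methoxy]-7-methylidene-1,2,4a,5,6,7,8,8a-octahydronaphthalen-1-yl]-2-oxoacetate (cis-fused all-cis cycloadduct), via Z-keto ester 15 (not isolated)
Conditions: Dess–Martin periodinane, NaHCO3, CH2Cl2, 0 °C to rt (40 °C if needed)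
Reagents that add atoms: none
Why: Dess–Martin oxidation of the allylic α-hydroxy ester gives Z-keto ester 15, whose electron-poor C6=C7 bond should be trapped at once by the tethered electron-rich 1-alkoxy-3-silyloxy diene in a concerted but asynchronous normal-demand [4+2] cycloaddition (an oxidation-triggered type 1 intramolecular Diels–Alder reaction; closest known types are cycloadditions of 1-alkoxy-3-silyloxy dienes with enones and oxidation-triggered cycloadditions of trienones), the nucleophilic diene terminus C1 matching the β-carbon C6. Ring B closes as the cyclohexene of the cycloaddition (bonds C1–C6 and C7–C8) and ring A closes in the same event as the six-membered ring that the four-atom tether C2–C5 spans between C1 and C6. The Z dienophile makes H6 and H7 cis, the E,Z diene puts the C8 oxygen cis to the C1–C2 bond, and the endo (Alder) transition state, with the keto ester and the tether both under the diene, puts C5 and C11 on the face of C2 and O8, so that C1, C6, C7 and C8 should come out all-cis with a cis ring fusion. The absolute sense comes from C5: 1,3-allylic strain with the cis keto ester holds H5 in the alkene plane, the diene can reach C6 only from the face that carries C4, and the silyloxy group points away from it. The step therefore needs endo over exo and one π-face; secondary overlap with the keto ester carbonyls secures the first and the Z-allylic silyloxy stereocentre the second, while the C1 configuration, the only one not yet that of the target, is corrected in step 12.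

Step 11
Reactants: 16 cis-fused keto ester cycloadduct
Product: 17 tert-butyl 2-[(1R,2S,4aR,8S,8aR)-4,8-bis{[tert-butyl(dimethyl)silyl]oxy}-2-[(4-methoxyphenyl)methoxy]-7-methylidene-1,2,4a,5,6,7,8,8a-octahydronaphthalen-1-yl]prop-2-enoate
Conditions: Ph3PCH3Br, KHMDS, THF, −78 to 0 °C
Reagents that add atoms: methylenetriphenylphosphorane (C=P(c1ccccc1)(c1ccccc1)c1ccccc1)
Why: Wittig methylenation of the very electrophilic ketone of the α-keto ester should be faster at −78 °C than enolisation toward C7, so the acrylate (C11=C13 with the C12 ester) is installed directly without loss of the C7 configuration, the silyl enol ether and the tert-butyl ester being inert (descriptor changes are CIP priority changes only).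

Step 12
Reactants: 17 acrylate silyl enol ether
Product: 19 tert-butyl 2-[(1R,2R,4aS,8S,8aR)-8-{[tert-butyl(dimethyl)silyl]oxy}-2-[(4-methoxyphenyl)methoxy]-7-methylidene-4-oxodecahydronaphthalen-1-yl]prop-2-enoate (trans-fused), via cis-fused ketone 18 (not isolated)
Conditions: HF·pyridine, pyridine, THF, 0 °C; then DBU (0.2 equiv), CH2Cl2, 0 °C to rt
Reagents that add atoms: none
Why: Buffered HF hydrolyses only the silyl enol ether (protonation at C9) to cis-fused ketone 18, and catalytic DBU should then epimerise C1 through the C10 enolate to the trans-fused decalone, which is strongly favoured because the all-cis isomer carries a 1,3-diaxial pair in either chair (thermodynamic epimerisation of an α-stereocentre).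

Step 13
Reactants: 19 trans-fused C10 ketone
Product: 20 tert-butyl 2-[(1R,2R,4aS,8S,8aS)-8-{[tert-butyl(dimethyl)silyl]oxy}-2-[(4-methoxyphenyl)methoxy]-4,7-dimethylidenedecahydronaphthalen-1-yl]prop-2-enoate
Conditions: Zn, CH2Br2, TiCl4, THF/CH2Cl2, 0 °C to rt
Reagents that add atoms: dibromomethane (BrCBr)
Why: Takai–Lombardo methylenation, a non-basic titanium–zinc methylene transfer, should convert the enolisable β-alkoxy ketone at C10 into the exocyclic methylene without β-elimination or epimerisation and ignores the esters.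

Step 14
Reactants: 20 C5 silyl ether with exocyclic C4=C15
Product: 21 tert-butyl 2-[(1R,2R,4aS,8aS)-7-({[tert-butyl(dimethyl)silyl]oxy}methyl)-2-[(4-methoxyphenyl)methoxy]-4-methylidene-1,2,3,4,4a,5,6,8a-octahydronaphthalen-1-yl]prop-2-enoate
Conditions: Re2O7 (5 mol%), Et2O, 0 °C to rt
Reagents that add atoms: none
Why: Re2O7-catalysed 1,3-transposition of the allylic silyl ether through an allyl perrhenate [3,3] shift moves oxygen from C5 to C15 and the double bond from C4=C15 to C4=C5, driven by the more substituted endocyclic alkene and the less hindered primary silyl ether; the auxiliary C5 stereocentre disappears.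

Step 15
Reactants: 21 C15 silyl ether C8 4-methoxybenzyl ether
Product: 22 tert-butyl 2-[(1R,2R,4aS,8aS)-7-({[tert-butyl(dimethyl)silyl]oxy}methyl)-2-hydroxy-4-methylidene-1,2,3,4,4a,5,6,8a-octahydronaphthalen-1-yl]prop-2-enoate
Conditions: DDQ, CH2Cl2/pH 7 buffer, 0 °C
Reagents that add atoms: none
Why: Oxidative cleavage of the 4-methoxybenzyl ether (hydride abstraction by DDQ, then hydrolysis of the oxocarbenium ion) frees only the C8 hydroxyl, and the bulky tert-butyl ester suppresses lactonisation of the resulting γ-hydroxy ester.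

Step 16
Reactants: 23 1,1,1,3,3,3-hexafluoropropan-2-yl acrylate; 24 (tert-butyldimethylsilyloxy)acetaldehyde
Product: 25 1,1,1,3,3,3-hexafluoropropan-2-yl (3S)-4-{[tert-butyl(dimethyl)silyl]oxy}-3-hydroxy-2-methylidenebutanoate
Conditions: β-isocupreidine (10 mol%), DMF, −55 °C
Reagents that add atoms: none
Why: Asymmetric Morita–Baylis–Hillman reaction: the cinchona-derived amine–phenol catalyst adds to the activated acrylate and its hydrogen-bonded aldol step fixes the carbinol, which should be S here (the spatial sense that is named R for simple alkyl aldehydes).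

Step 17
Reactants: 25 Morita–Baylis–Hillman adduct
Product: 26 1,1,1,3,3,3-hexafluoropropan-2-yl (3S)-3,4-bis{[tert-butyl(dimethyl)silyl]oxy}-2-methylidenebutanoate
Conditions: TBSOTf, 2,6-lutidine, CH2Cl2, −78 °C
Reagents that add atoms: tert-butyldimethylsilyl trifluoromethanesulfonate (CC(C)(C)[Si](C)(C)OS(=O)(=O)C(F)(F)F)
Why: Silylation of the secondary allylic alcohol with a silyl triflate and a hindered base avoids acyl transfer or conjugate addition and does not touch the stereocentre.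

Step 18
Reactants: 26 bis-silyl hexafluoroisopropyl ester
Product: 27 (3S)-3,4-bis{[tert-butyl(dimethyl)silyl]oxy}-2-methylidenebutanoic acid
Conditions: LiOH, THF/H2O, 0 °C; aq. HCl to pH 3
Reagents that add atoms: lithium hydroxide ([Li+].[OH-])
Why: Saponification of the activated hexafluoroisopropyl ester should proceed at 0 °C, conditions under which the silyl ethers and the acrylate survive.

Step 19
Reactants: 22 C8 alcohol; 27 (3S)-3,4-bis{[tert-butyl(dimethyl)silyl]oxy}-2-methylidenebutanoic acid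
Product: 29 (1R,2R,4aS,8aS)-1-[3-(tert-butoxy)-3-oxoprop-1-en-2-yl]-7-({[tert-butyl(dimethyl)silyl]oxy}methyl)-4-methylidene-1,2,3,4,4a,5,6,8a-octahydronaphthalen-2-yl (3S)-3,4-bis{[tert-butyl(dimethyl)silyl]oxy}-2-methylidenebutanoate, via mixed anhydride 28 (not isolated)
Conditions: 2,4,6-trichlorobenzoyl chloride, Et3N, THF, rt; then 22, DMAP, toluene, rt
Reagents that add atoms: none
Why: Yamaguchi esterification acylates the hindered equatorial C8 hydroxyl through the acylpyridinium ion of the mixed anhydride with retention at C8 (the C–O bond is not broken), the tert-butyl ester resisting intramolecular transesterification.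

Step 20
Reactants: 29 fully protected ester
Product: 31 2-[(1R,2R,4aS,8aS)-2-{[(3S)-3,4-dihydroxy-2-methylidenebutanoyl]oxy}-7-(hydroxymethyl)-4-methylidene-1,2,3,4,4a,5,6,8a-octahydronaphthalen-1-yl]prop-2-enoic acid (CNP0460913.2), via silyl ester 30 (not isolated)
Conditions: TMSOTf, 2,6-lutidine, CH2Cl2, 0 °C; then HF·pyridine, pyridine, THF, 0 °C to rt
Reagents that add atoms: none
Why: Silyl triflate-mediated cleavage of the tert-butyl ester (loss of 2-methylpropene) followed by fluoride desilylation of the silyl ester and the three silyl ethers should free the acid, the allylic alcohol and the diol under non-basic conditions, so that the γ-hydroxy ester side chain does not lactonise.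

Compound list
1 | ε-caprolactone (oxepan-2-one) | O=C1CCCCCO1 | starting material
2 | 6-hydroxy-N-methoxy-N-methylhexanamide | CON(C)C(=O)CCCCCO | intermediate
3 | N-methoxy-N-methyl-6-oxohexanamide | CON(C)C(=O)CCCCC=O | intermediate
4 | 5-formyl-N-methoxy-N-methylhex-5-enamide | CON(C)C(=O)CCCC(=C)C=O | intermediate
5 | trimethylsilylacetylene | C#C[Si](C)(C)C | starting material
6 | (6R)-6-hydroxy-N-methoxy-N-methyl-5-methylidene-8-(trimethylsilyl)oct-7-ynamide | CON(C)C(=O)CCCC(=C)[C@@H](O)C#C[Si](C)(C)C | intermediate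
7 | (8R)-8-hydroxy-7-methylidene-10-(trimethylsilyl)deca-1,9-diyn-3-one | C#CC(=O)CCCC(=C)[C@@H](O)C#C[Si](C)(C)C | intermediate
8 | (1E,8R)-8-hydroxy-1-[(4-methoxyphenyl)methoxy]-7-methylidene-10-(trimethylsilyl)dec-1-en-9-yn-3-one | COc1ccc(CO/C=C/C(=O)CCCC(=C)[C@@H](O)C#C[Si](C)(C)C)cc1 | intermediate (not isolated)
9 | (1E,8R)-8-hydroxy-1-[(4-methoxyphenyl)methoxy]-7-methylidenedec-1-en-9-yn-3-one | COc1ccc(CO/C=C/C(=O)CCCC(=C)[C@@H](O)C#C)cc1 | intermediate
10 | (1E,3Z,8R)-3,8-bis{[tert-butyl(dimethyl)silyl]oxy}-1-[(4-methoxyphenyl)methoxy]-7-methylidenedeca-1,3-dien-9-yne | COc1ccc(CO/C=C/C(O[Si](C)(C)C(C)(C)C)=C/CCC(=C)[C@@H](O[Si](C)(C)C(C)(C)C)C#C)cc1 | intermediate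
11 | tert-butyl glyoxylate (tert-butyl 2-oxoacetate) | O=CC(=O)OC(C)(C)C | starting material
12 | lithium acetylide of 10 | COc1ccc(CO/C=C/C(O[Si](C)(C)C(C)(C)C)=C/CCC(=C)[C@@H](O[Si](C)(C)C(C)(C)C)C#C[Li])cc1 | intermediate (not isolated)
13 | tert-butyl (5R,9Z,11E)-5,10-bis{[tert-butyl(dimethyl)silyl]oxy}-2-hydroxy-12-[(4-methoxyphenyl)methoxy]-6-methylidenedodeca-9,11-dien-3-ynoate (both C2 epimers) | COc1ccc(CO/C=C/C(O[Si](C)(C)C(C)(C)C)=C/CCC(=C)[C@@H](O[Si](C)(C)C(C)(C)C)C#CC(O)C(=O)OC(C)(C)C)cc1 | intermediate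
14 | tert-butyl (3Z,5S,9Z,11E)-5,10-bis{[tert-butyl(dimethyl)silyl]oxy}-2-hydroxy-12-[(4-methoxyphenyl)methoxy]-6-methylidenedodeca-3,9,11-trienoate (both C2 epimers) | COc1ccc(CO/C=C/C(O[Si](C)(C)C(C)(C)C)=C/CCC(=C)[C@@H](O[Si](C)(C)C(C)(C)C)/C=C\C(O)C(=O)OC(C)(C)C)cc1 | intermediate
15 | tert-butyl (3Z,5S,9Z,11E)-5,10-bis{[tert-butyl(dimethyl)silyl]oxy}-12-[(4-methoxyphenyl)methoxy]-6-methylidene-2-oxododeca-3,9,11-trienoate | COc1ccc(CO/C=C/C(O[Si](C)(C)C(C)(C)C)=C/CCC(=C)[C@@H](O[Si](C)(C)C(C)(C)C)/C=C\C(=O)C(=O)OC(C)(C)C)cc1 | intermediate (not isolated)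
16 | tert-butyl 2-[(1S,2R,4aR,8S,8aS)-4,8-bis{[tert-butyl(dimethyl)silyl]oxy}-2-[(4-methoxyphenyl)methoxy]-7-methylidene-1,2,4a,5,6,7,8,8a-octahydronaphthalen-1-yl]-2-oxoacetate (cis-fused; H1, H6, H7, H8 of the cadinane skeleton all cis) | O=C(C(=O)OC(C)(C)C)[C@H]1[C@H]2[C@H](O[Si](C)(C)C(C)(C)C)C(=C)CC[C@H]2C(O[Si](C)(C)C(C)(C)C)=C[C@H]1OCc1ccc(OC)cc1 | intermediate
17 | tert-butyl 2-[(1R,2S,4aR,8S,8aR)-4,8-bis{[tert-butyl(dimethyl)silyl]oxy}-2-[(4-methoxyphenyl)methoxy]-7-methylidene-1,2,4a,5,6,7,8,8a-octahydronaphthalen-1-yl]prop-2-enoate (cis-fused) | C=C(C(=O)OC(C)(C)C)[C@H]1[C@H]2[C@H](O[Si](C)(C)C(C)(C)C)C(=C)CC[C@H]2C(O[Si](C)(C)C(C)(C)C)=C[C@H]1OCc1ccc(OC)cc1 | intermediate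
18 | tert-butyl 2-[(1R,2R,4aR,8S,8aR)-8-{[tert-butyl(dimethyl)silyl]oxy}-2-[(4-methoxyphenyl)methoxy]-7-methylidene-4-oxodecahydronaphthalen-1-yl]prop-2-enoate (cis-fused) | C=C(C(=O)OC(C)(C)C)[C@H]1[C@H]2[C@H](O[Si](C)(C)C(C)(C)C)C(=C)CC[C@H]2C(=O)C[C@H]1OCc1ccc(OC)cc1 | intermediate (not isolated)
19 | tert-butyl 2-[(1R,2R,4aS,8S,8aR)-8-{[tert-butyl(dimethyl)silyl]oxy}-2-[(4-methoxyphenyl)methoxy]-7-methylidene-4-oxodecahydronaphthalen-1-yl]prop-2-enoate (trans-fused) | C=C(C(=O)OC(C)(C)C)[C@H]1[C@H]2[C@H](O[Si](C)(C)C(C)(C)C)C(=C)CC[C@@H]2C(=O)C[C@H]1OCc1ccc(OC)cc1 | intermediate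
20 | tert-butyl 2-[(1R,2R,4aS,8S,8aS)-8-{[tert-butyl(dimethyl)silyl]oxy}-2-[(4-methoxyphenyl)methoxy]-4,7-dimethylidenedecahydronaphthalen-1-yl]prop-2-enoate | C=C(C(=O)OC(C)(C)C)[C@H]1[C@H]2[C@H](O[Si](C)(C)C(C)(C)C)C(=C)CC[C@@H]2C(=C)C[C@H]1OCc1ccc(OC)cc1 | intermediate
21 | tert-butyl 2-[(1R,2R,4aS,8aS)-7-({[tert-butyl(dimethyl)silyl]oxy}methyl)-2-[(4-methoxyphenyl)methoxy]-4-methylidene-1,2,3,4,4a,5,6,8a-octahydronaphthalen-1-yl]prop-2-enoate | C=C(C(=O)OC(C)(C)C)[C@H]1[C@H]2C=C(CO[Si](C)(C)C(C)(C)C)CC[C@@H]2C(=C)C[C@H]1OCc1ccc(OC)cc1 | intermediate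
22 | tert-butyl 2-[(1R,2R,4aS,8aS)-7-({[tert-butyl(dimethyl)silyl]oxy}methyl)-2-hydroxy-4-methylidene-1,2,3,4,4a,5,6,8a-octahydronaphthalen-1-yl]prop-2-enoate | C=C(C(=O)OC(C)(C)C)[C@H]1[C@H]2C=C(CO[Si](C)(C)C(C)(C)C)CC[C@@H]2C(=C)C[C@H]1O | intermediate
23 | 1,1,1,3,3,3-hexafluoropropan-2-yl acrylate | C=CC(=O)OC(C(F)(F)F)C(F)(F)F | starting material
24 | (tert-butyldimethylsilyloxy)acetaldehyde | O=CCO[Si](C)(C)C(C)(C)C | starting material
25 | 1,1,1,3,3,3-hexafluoropropan-2-yl (3S)-4-{[tert-butyl(dimethyl)silyl]oxy}-3-hydroxy-2-methylidenebutanoate | C=C(C(=O)OC(C(F)(F)F)C(F)(F)F)[C@H](O)CO[Si](C)(C)C(C)(C)C | intermediate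
26 | 1,1,1,3,3,3-hexafluoropropan-2-yl (3S)-3,4-bis{[tert-butyl(dimethyl)silyl]oxy}-2-methylidenebutanoate | C=C(C(=O)OC(C(F)(F)F)C(F)(F)F)[C@H](O[Si](C)(C)C(C)(C)C)CO[Si](C)(C)C(C)(C)C | intermediate
27 | (3S)-3,4-bis{[tert-butyl(dimethyl)silyl]oxy}-2-methylidenebutanoic acid | C=C(C(=O)O)[C@H](O[Si](C)(C)C(C)(C)C)CO[Si](C)(C)C(C)(C)C | intermediate
28 | (3S)-3,4-bis{[tert-butyl(dimethyl)silyl]oxy}-2-methylidenebutanoic 2,4,6-trichlorobenzoic anhydride | C=C(C(=O)OC(=O)c1c(Cl)cc(Cl)cc1Cl)[C@H](O[Si](C)(C)C(C)(C)C)CO[Si](C)(C)C(C)(C)C | intermediate (not isolated)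
29 | (1R,2R,4aS,8aS)-1-[3-(tert-butoxy)-3-oxoprop-1-en-2-yl]-7-({[tert-butyl(dimethyl)silyl]oxy}methyl)-4-methylidene-1,2,3,4,4a,5,6,8a-octahydronaphthalen-2-yl (3S)-3,4-bis{[tert-butyl(dimethyl)silyl]oxy}-2-methylidenebutanoate | C=C(C(=O)OC(C)(C)C)[C@H]1[C@H]2C=C(CO[Si](C)(C)C(C)(C)C)CC[C@@H]2C(=C)C[C@H]1OC(=O)C(=C)[C@H](O[Si](C)(C)C(C)(C)C)CO[Si](C)(C)C(C)(C)C | intermediate
30 | trimethylsilyl ester corresponding to 29 (tert-butyl replaced by trimethylsilyl) | C=C(C(=O)O[Si](C)(C)C)[C@H]1[C@H]2C=C(CO[Si](C)(C)C(C)(C)C)CC[C@@H]2C(=C)C[C@H]1OC(=O)C(=C)[C@H](O[Si](C)(C)C(C)(C)C)CO[Si](C)(C)C(C)(C)C | intermediate (not isolated)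
31 | 2-[(1R,2R,4aS,8aS)-2-{[(3S)-3,4-dihydroxy-2-methylidenebutanoyl]oxy}-7-(hydroxymethyl)-4-methylidene-1,2,3,4,4a,5,6,8a-octahydronaphthalen-1-yl]prop-2-enoic acid (CNP0460913.2) | C=C(C(=O)O)[C@H]1[C@H]2C=C(CO)CC[C@@H]2C(=C)C[C@H]1OC(=O)C(=C)[C@H](O)CO | target

Total step count: 20. Longest linear sequence: 17 steps (steps 1–15, 19 and 20, from ε-caprolactone); the side-chain acid 27 takes 3 steps (16–18).

Steps most likely to fail

1. Step 10 (key step). Process at risk: erosion of the endo preference at the temperature at which the oxidation runs, and attack of the hypervalent iodine oxidant on the electron-rich silyl dienol ether before cyclisation. Fallback (dienophile first, diene last): the fallback sets out from 9. The hydroxyl alone is silylated (TBSCl, imidazole, DMF) to the enone silyl ether F1. Zn(OTf)2/Et3N-mediated addition of the alkyne to 11 gives hydroxy ester F2, Lindlar semi-hydrogenation gives Z-alkene F3, and Dess–Martin oxidation gives the Z-keto ester enone F4, which carries no diene and can be handled cold. Soft enolisation (TBSOTf, Et3N, CH2Cl2, −78 °C) then generates 15 at low temperature, and the cycloaddition on slow warming comes back to the route at 16.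

2. Step 12. Process at risk: base-induced β-elimination of the C8 alkoxy group from the C9 enolate competing with epimerisation at C1. Fallback (free hydroxyl instead of ether during the epimerisation): the fallback sets out from 18, isolated after the HF·pyridine hydrolysis. DDQ removes the 4-methoxybenzyl group to give the cis-fused hydroxy ketone F5, whose hydroxide is a far poorer leaving group. DBU epimerisation gives the trans-fused hydroxy ketone F6, Takai–Lombardo methylenation (Zn, CH2Br2, TiCl4) gives the hydroxy diene F7, and Re2O7-catalysed transposition of its allylic silyl ether comes back to the route at 22.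

3. Step 14. Process at risk: incomplete transposition and acid-type ionisation of the allylic silyl ether, leading to elimination or to migration of the exocyclic C10 alkene. Fallback (ionisation through an allylpalladium complex instead of a sigmatropic shift): the fallback sets out from 20. TBAF gives the allylic alcohol F8 and Ac2O/DMAP the secondary acetate F9. Pd(PPh3)4 (zerovalent palladium) in THF equilibrates F9 through the allyl complex to the primary acetate F10 with the trisubstituted C4=C5 alkene (Tsuji–Trost-type allylic transposition). Methanolysis (K2CO3, MeOH, 0 °C) gives the primary alcohol F11, and TBSCl/imidazole comes back to the route at 21.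

Further compounds
F1 | step 10 | (1E,8R)-8-{[tert-butyl(dimethyl)silyl]oxy}-1-[(4-methoxyphenyl)methoxy]-7-methylidenedec-1-en-9-yn-3-one | COc1ccc(CO/C=C/C(=O)CCCC(=C)[C@@H](O[Si](C)(C)C(C)(C)C)C#C)cc1
F2 | step 10 | tert-butyl (5R,11E)-5-{[tert-butyl(dimethyl)silyl]oxy}-2-hydroxy-12-[(4-methoxyphenyl)methoxy]-6-methylidene-10-oxododec-11-en-3-ynoate (both C2 epimers) | COc1ccc(CO/C=C/C(=O)CCCC(=C)[C@@H](O[Si](C)(C)C(C)(C)C)C#CC(O)C(=O)OC(C)(C)C)cc1
F3 | step 10 | tert-butyl (3Z,5S,11E)-5-{[tert-butyl(dimethyl)silyl]oxy}-2-hydroxy-12-[(4-methoxyphenyl)methoxy]-6-methylidene-10-oxododeca-3,11-dienoate (both C2 epimers) | COc1ccc(CO/C=C/C(=O)CCCC(=C)[C@@H](O[Si](C)(C)C(C)(C)C)/C=C\C(O)C(=O)OC(C)(C)C)cc1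
F4 | step 10 | tert-butyl (3Z,5S,11E)-5-{[tert-butyl(dimethyl)silyl]oxy}-12-[(4-methoxyphenyl)methoxy]-6-methylidene-2,10-dioxododeca-3,11-dienoate | COc1ccc(CO/C=C/C(=O)CCCC(=C)[C@@H](O[Si](C)(C)C(C)(C)C)/C=C\C(=O)C(=O)OC(C)(C)C)cc1
F5 | step 12 | tert-butyl 2-[(1R,2R,4aR,8S,8aR)-8-{[tert-butyl(dimethyl)silyl]oxy}-2-hydroxy-7-methylidene-4-oxodecahydronaphthalen-1-yl]prop-2-enoate (cis-fused) | C=C(C(=O)OC(C)(C)C)[C@H]1[C@H]2[C@H](O[Si](C)(C)C(C)(C)C)C(=C)CC[C@H]2C(=O)C[C@H]1O
F6 | step 12 | tert-butyl 2-[(1R,2R,4aS,8S,8aR)-8-{[tert-butyl(dimethyl)silyl]oxy}-2-hydroxy-7-methylidene-4-oxodecahydronaphthalen-1-yl]prop-2-enoate (trans-fused) | C=C(C(=O)OC(C)(C)C)[C@H]1[C@H]2[C@H](O[Si](C)(C)C(C)(C)C)C(=C)CC[C@@H]2C(=O)C[C@H]1O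
F7 | step 12 | tert-butyl 2-[(1R,2R,4aS,8S,8aS)-8-{[tert-butyl(dimethyl)silyl]oxy}-2-hydroxy-4,7-dimethylidenedecahydronaphthalen-1-yl]prop-2-enoate | C=C(C(=O)OC(C)(C)C)[C@H]1[C@H]2[C@H](O[Si](C)(C)C(C)(C)C)C(=C)CC[C@@H]2C(=C)C[C@H]1O
F8 | step 14 | tert-butyl 2-[(1R,2R,4aS,8S,8aS)-8-hydroxy-2-[(4-methoxyphenyl)methoxy]-4,7-dimethylidenedecahydronaphthalen-1-yl]prop-2-enoate | C=C(C(=O)OC(C)(C)C)[C@H]1[C@H]2[C@H](O)C(=C)CC[C@@H]2C(=C)C[C@H]1OCc1ccc(OC)cc1
F9 | step 14 | tert-butyl 2-[(1R,2R,4aS,8S,8aS)-8-acetoxy-2-[(4-methoxyphenyl)methoxy]-4,7-dimethylidenedecahydronaphthalen-1-yl]prop-2-enoate | C=C(C(=O)OC(C)(C)C)[C@H]1[C@H]2[C@H](OC(C)=O)C(=C)CC[C@@H]2C(=C)C[C@H]1OCc1ccc(OC)cc1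
F10 | step 14 | tert-butyl 2-[(1R,2R,4aS,8aS)-7-(acetoxymethyl)-2-[(4-methoxyphenyl)methoxy]-4-methylidene-1,2,3,4,4a,5,6,8a-octahydronaphthalen-1-yl]prop-2-enoate | C=C(C(=O)OC(C)(C)C)[C@H]1[C@H]2C=C(COC(C)=O)CC[C@@H]2C(=C)C[C@H]1OCc1ccc(OC)cc1
F11 | step 14 | tert-butyl 2-[(1R,2R,4aS,8aS)-7-(hydroxymethyl)-2-[(4-methoxyphenyl)methoxy]-4-methylidene-1,2,3,4,4a,5,6,8a-octahydronaphthalen-1-yl]prop-2-enoate | C=C(C(=O)OC(C)(C)C)[C@H]1[C@H]2C=C(CO)CC[C@@H]2C(=C)C[C@H]1OCc1ccc(OC)cc1
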